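**Retrosynthetic overview**

- The target is a flavonol. The last operations are introduction of the C3 hydroxyl on flavone 22 (C3 lithiation, borylation, oxidation) and hydrogenolysis of three benzyl ethers.
- Ring C is cut at C8a–O1, C4a–C4 and O1–C2, giving aryne 20 (released from silyl triflate 9) and arylpropiolic acid 19, which supplies C2, C3, C4 and ring B in one piece.
- The strategy rests on this feature: ring A carries O1 on C8a and the C4 carbonyl on the neighbouring C4a, and the C5 methoxy flanks C4a. A C4a≡C8a aryne is therefore polarised so that the carboxylate oxygen enters at C8a and the acyl carbon ends up on C4a.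
- 9 comes from 2,3,4-trihydroxybenzaldehyde (oxygen pattern fixed by a Dakin-type oxidation). 19 comes from 2-hydroxy-5-iodobenzaldehyde and (2R)-3-bromo-2-methylpropan-1-ol (stereocentre from the chiral pool) by Wittig olefination, diimide reduction and Pd coupling with propiolic acid.
- Ring order: rings A and B are bought; ring C is the only ring formed (step 12).

Key step: step 12

Remark on the chemistry: the Wittig olefin 16 is drawn as the Z isomer expected from a non-stabilised ylide; any E isomer converges in step 10, so the geometry has no consequence. The (2R) bromo alcohol 10 gives the (S) centre of the target because only the CIP priorities change along the route, not the spatial arrangement.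

**Route**

Step 1
Reactants: 1 2,3,4-trihydroxybenzaldehyde
Product: 2 4-(benzyloxy)-2,3-dihydroxybenzaldehyde
Conditions: BnBr (1.0 equiv), NaHCO3, NaI (cat.), DMF, 40 °C
Reagents that add atoms: benzyl bromide, BrCc1ccccc1
Why: Williamson etherification; the 4-OH is para to the formyl group and the most acidic phenol (the 2-OH is hydrogen-bonded to C=O), so one equivalent of benzyl bromide with a weak base should alkylate O4 selectively.

Step 2
Reactants: 2 4-(benzyloxy)-2,3-dihydroxybenzaldehyde
Product: 3 4-(benzyloxy)-2,3-dimethoxybenzaldehyde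
Conditions: MeI (3 equiv), K2CO3, DMF, rt → 50 °C
Reagents that add atoms: iodomethane, CI
Why: Williamson methylation of both remaining phenols; the chelated 2-OH reacts in DMF on warming, and the aldehyde and benzyl ether are inert.

Step 3
Reactants: 3 4-(benzyloxy)-2,3-dimethoxybenzaldehyde
Product: 5 4-(benzyloxy)-2,3-dimethoxyphenol, via aryl formate 4 (not isolated)
Conditions: mCPBA, CH2Cl2, 0 °C → rt; then K2CO3 (0.2 equiv), MeOH, rt
Reagents that add atoms: 3-chloroperoxybenzoic acid, OOC(=O)c1cccc(Cl)c1
Why: Baeyer–Villiger (Dakin-type) oxidation; the electron-rich aryl group migrates to give formate 4, which is methanolysed to the phenol, so the new oxygen sits exactly on the former formyl carbon.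

Step 4
Reactants: 5 4-(benzyloxy)-2,3-dimethoxyphenol
Product: 6 4-(benzyloxy)-6-bromo-2,3-dimethoxyphenol
Conditions: NBS (1.0 equiv), i-Pr2NH (10 mol %), CH2Cl2, −20 → 0 °C
Reagents that add atoms: N-bromosuccinimide, O=C1CCC(=O)N1Br
Why: Electrophilic aromatic bromination directed by the free phenol; C6 is the only open position ortho to OH (and para to the C3 methoxy), and the amine-mediated NBS protocol should deliver bromine ortho to the hydroxyl rather than to C5 beside the benzyl ether.

Step 5
Reactants: 6 4-(benzyloxy)-6-bromo-2,3-dimethoxyphenol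
Product: 9 4-(benzyloxy)-2,3-dimethoxy-6-(trimethylsilyl)phenyl trifluoromethanesulfonate, via aryl trimethylsilyl ether 7 (not isolated), via lithium silylphenoxide 8 (not isolated)
Conditions: HN(SiMe3)2, THF, 70 °C, then evaporation; n-BuLi, THF, −100 → −80 °C; Tf2O, −100 °C → rt
Reagents that add atoms: hexamethyldisilazane, C[Si](C)(C)N[Si](C)(C)C; trifluoromethanesulfonic anhydride, O=S(=O)(OS(=O)(=O)C(F)(F)F)C(F)(F)F
Why: O-silylation, fast bromine–lithium exchange and 1,3-O→C silyl migration (retro-Brook rearrangement) place silicon on C6 and leave the lithium phenoxide, which is triflated in the same flask; this is the standard sequence to o-silylaryl triflates.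

Step 6
Reactants: 10 (2R)-3-bromo-2-methylpropan-1-ol
Product: 11 {[(2R)-3-bromo-2-methylpropoxy]methyl}benzene
Conditions: BnOC(=NH)CCl3, TfOH (cat.), CH2Cl2/cyclohexane, 0 °C → rt
Reagents that add atoms: benzyl 2,2,2-trichloroacetimidate, N=C(OCc1ccccc1)C(Cl)(Cl)Cl
Why: Acid-catalysed benzylation with the trichloroacetimidate avoids an alkoxide that could displace or eliminate the bromide; the stereocentre comes from the chiral pool and is not touched.

Step 7
Reactants: 11 {[(2R)-3-bromo-2-methylpropoxy]methyl}benzene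
Product: 12 [(2R)-3-(benzyloxy)-2-methylpropyl]triphenylphosphonium bromide
Conditions: PPh3 (1.5 equiv), neat, 110 °C
Reagents that add atoms: triphenylphosphine, c1ccc(cc1)P(c1ccccc1)c1ccccc1
Why: SN2 quaternisation of the phosphine by the primary bromide; the β-branch slows but does not prevent it at this temperature, and the stereocentre is not involved.

Step 8
Reactants: 13 2-hydroxy-5-iodobenzaldehyde
Product: 14 2-(benzyloxy)-5-iodobenzaldehyde
Conditions: BnBr, K2CO3, DMF, rt
Reagents that add atoms: benzyl bromide, BrCc1ccccc1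
Why: Williamson benzylation of the phenol; the aldehyde and aryl iodide are inert.

Step 9
Reactants: 12 [(2R)-3-(benzyloxy)-2-methylpropyl]triphenylphosphonium bromide; 14 2-(benzyloxy)-5-iodobenzaldehyde
Product: 16 1-(benzyloxy)-2-[(1Z,3S)-4-(benzyloxy)-3-methylbut-1-en-1-yl]-4-iodobenzene, via phosphorus ylide 15 (not isolated)
Conditions: 12, NaN(SiMe3)2 (0.95 equiv to 12), THF, −78 → 0 °C; then 14, −78 °C → rt
Reagents that add atoms: none
Why: Wittig olefination with a non-stabilised ylide should give mainly the Z alkene; the amide base spares the aryl iodide, and the hydrogen at the stereocentre is not acidic under these conditions, so the configuration is kept.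

Step 10
Reactants: 16 1-(benzyloxy)-2-[(1Z,3S)-4-(benzyloxy)-3-methylbut-1-en-1-yl]-4-iodobenzene
Product: 17 1-(benzyloxy)-2-[(3S)-4-(benzyloxy)-3-methylbutyl]-4-iodobenzene
Conditions: TsNHNH2 (excess, portionwise), NaOAc, DME/H2O, reflux
Reagents that add atoms: none
Why: Diimide reduction; concerted syn transfer of H2 to the C=C leaves the aryl iodide and benzyl ethers untouched and, unlike metal-catalysed hydrogenation, cannot migrate the double bond through the allylic stereocentre.

Step 11
Reactants: 17 1-(benzyloxy)-2-[(3S)-4-(benzyloxy)-3-methylbutyl]-4-iodobenzene; 18 prop-2-ynoic acid (propiolic acid)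
Product: 19 3-{4-(benzyloxy)-3-[(3S)-4-(benzyloxy)-3-methylbutyl]phenyl}prop-2-ynoic acid
Conditions: Pd(PPh3)4 (3 mol %), DBU (2.4 equiv), DMSO, 35 °C; aq. HCl work-up
Reagents that add atoms: none
Why: Copper-free Sonogashira-type coupling of the aryl iodide with propiolic acid as its amidinium salt; the iodide allows a temperature well below that at which arylpropiolic acids decarboxylate.

Step 12
Reactants: 9 4-(benzyloxy)-2,3-dimethoxy-6-(trimethylsilyl)phenyl trifluoromethanesulfonate (1.5 equiv); 19 3-{4-(benzyloxy)-3-[(3S)-4-(benzyloxy)-3-methylbutyl]phenyl}prop-2-ynoic acid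
Product: 22 7-(benzyloxy)-2-{4-(benzyloxy)-3-[(3S)-4-(benzyloxy)-3-methylbutyl]phenyl}-5,6-dimethoxy-4H-chromen-4-one, via aryne 20 (not isolated), via hydroxyaryl ynone 21 (not isolated)
Conditions: CsF (4 equiv), THF, 125 °C, sealed tube
Reagents that add atoms: none
Why: Fluoride removes the silyl group of 9 and triflate leaves to give aryne 20; the caesium carboxylate of 19 adds through oxygen at C8a, the aryl anion formed at C4a attacks its own ester carbonyl through a four-membered transition structure, and C–O cleavage gives the phenoxide of ynone 21 (net insertion of the aryne into the acid C–O bond). The closest known reaction type is the fluoride-induced C–O insertion of arynes into carboxylic acids, which gives o-hydroxyaryl ketones and, from arylpropiolic acids, flavones. Ring C then closes by 6-endo-dig oxa-Michael addition of the C8a phenoxide to the ynone β-carbon (C2), and protonation at C3 gives the pyranone; in the aprotic medium this closure should be preferred over 5-exo closure to an aurone. No stereocentre is formed and the remote (S) centre takes no part. The step needs regioselective addition to the unsymmetrical aryne: the inductively withdrawing C5 methoxy beside C4a distorts the aryne so that the nucleophile enters at the distal, unhindered C8a (flanked only by C8–H) and the charge develops at C4a, while the weaker effects of the C6 methoxy and C7 benzyloxy groups roughly cancel.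

Step 13
Reactants: 22 7-(benzyloxy)-2-{4-(benzyloxy)-3-[(3S)-4-(benzyloxy)-3-methylbutyl]phenyl}-5,6-dimethoxy-4H-chromen-4-one
Product: 25 7-(benzyloxy)-2-{4-(benzyloxy)-3-[(3S)-4-(benzyloxy)-3-methylbutyl]phenyl}-3-hydroxy-5,6-dimethoxy-4H-chromen-4-one, via 3-lithioflavone 23 (not isolated), via lithium trimethoxyborate 24 (not isolated)
Conditions: LiN(i-Pr)2, THF, −78 °C; B(OMe)3, −78 → 0 °C; AcOH, 30% aq. H2O2, 0 °C → rt
Reagents that add atoms: hydrogen peroxide, OO
Why: Directed lithiation at C3 (the only vinylic C–H beside the carbonyl, with lithium held by the C4 oxygen), borylation and oxidation of the C–B bond is the established conversion of 5-alkoxyflavones into flavonols; all ether groups tolerate the sequence.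

Step 14
Reactants: 25 7-(benzyloxy)-2-{4-(benzyloxy)-3-[(3S)-4-(benzyloxy)-3-methylbutyl]phenyl}-3-hydroxy-5,6-dimethoxy-4H-chromen-4-one
Product: 26 3,7-dihydroxy-2-{4-hydroxy-3-[(3S)-4-hydroxy-3-methylbutyl]phenyl}-5,6-dimethoxy-4H-chromen-4-one (CNP0253239.1)
Conditions: H2 (1 atm), Pd(OH)2/C, EtOAc/MeOH, rt
Reagents that add atoms: none
Why: Catalytic hydrogenolysis removes the two aryl benzyl ethers and the primary alkyl benzyl ether in one operation; the pyranone double bond of a flavonol and the methyl ethers should survive, and the stereocentre is remote from any reacting bond.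

**Compound list**

1 | 2,3,4-trihydroxybenzaldehyde | O=Cc1ccc(O)c(O)c1O | starting material
2 | 4-(benzyloxy)-2,3-dihydroxybenzaldehyde | O=Cc1ccc(OCc2ccccc2)c(O)c1O | intermediate
3 | 4-(benzyloxy)-2,3-dimethoxybenzaldehyde | COc1c(C=O)ccc(OCc2ccccc2)c1OC | intermediate
4 | 4-(benzyloxy)-2,3-dimethoxyphenyl formate | COc1c(OC=O)ccc(OCc2ccccc2)c1OC | intermediate (not isolated)
5 | 4-(benzyloxy)-2,3-dimethoxyphenol | COc1c(O)ccc(OCc2ccccc2)c1OC | intermediate
6 | 4-(benzyloxy)-6-bromo-2,3-dimethoxyphenol | COc1c(O)c(Br)cc(OCc2ccccc2)c1OC | intermediate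
7 | [4-(benzyloxy)-6-bromo-2,3-dimethoxyphenoxy]trimethylsilane | COc1c(O[Si](C)(C)C)c(Br)cc(OCc2ccccc2)c1OC | intermediate (not isolated)
8 | lithium 4-(benzyloxy)-2,3-dimethoxy-6-(trimethylsilyl)phenolate | [Li+].COc1c([O-])c([Si](C)(C)C)cc(OCc2ccccc2)c1OC | intermediate (not isolated)
9 | 4-(benzyloxy)-2,3-dimethoxy-6-(trimethylsilyl)phenyl trifluoromethanesulfonate | COc1c(OS(=O)(=O)C(F)(F)F)c([Si](C)(C)C)cc(OCc2ccccc2)c1OC | intermediate
10 | (2R)-3-bromo-2-methylpropan-1-ol | BrC[C@H](C)CO | starting material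
11 | {[(2R)-3-bromo-2-methylpropoxy]methyl}benzene | BrC[C@H](C)COCc1ccccc1 | intermediate
12 | [(2R)-3-(benzyloxy)-2-methylpropyl]triphenylphosphonium bromide | [Br-].c1ccccc1[P+](c1ccccc1)(c1ccccc1)C[C@H](C)COCc1ccccc1 | intermediate
13 | 2-hydroxy-5-iodobenzaldehyde | O=Cc1cc(I)ccc1O | starting material
14 | 2-(benzyloxy)-5-iodobenzaldehyde | O=Cc1cc(I)ccc1OCc1ccccc1 | intermediate
15 | [(2R)-3-(benzyloxy)-2-methylpropylidene]triphenyl-λ5-phosphane | c1ccccc1P(c1ccccc1)(c1ccccc1)=C[C@H](C)COCc1ccccc1 | intermediate (not isolated)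
16 | 1-(benzyloxy)-2-[(1Z,3S)-4-(benzyloxy)-3-methylbut-1-en-1-yl]-4-iodobenzene | Ic1ccc(OCc2ccccc2)c(/C=C\[C@H](C)COCc2ccccc2)c1 | intermediate
17 | 1-(benzyloxy)-2-[(3S)-4-(benzyloxy)-3-methylbutyl]-4-iodobenzene | Ic1ccc(OCc2ccccc2)c(CC[C@H](C)COCc2ccccc2)c1 | intermediate
18 | prop-2-ynoic acid | OC(=O)C#C | starting material
19 | 3-{4-(benzyloxy)-3-[(3S)-4-(benzyloxy)-3-methylbutyl]phenyl}prop-2-ynoic acid | OC(=O)C#Cc1ccc(OCc2ccccc2)c(CC[C@H](C)COCc2ccccc2)c1 | intermediate
20 | 5-(benzyloxy)-3,4-dimethoxy-1,2-didehydrobenzene (aryne) | COC1=C(OC)C(OCc2ccccc2)=CC#C1 | intermediate (not isolated)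
21 | 1-[4-(benzyloxy)-6-hydroxy-2,3-dimethoxyphenyl]-3-{4-(benzyloxy)-3-[(3S)-4-(benzyloxy)-3-methylbutyl]phenyl}prop-2-yn-1-one | COc1c(OCc2ccccc2)cc(O)c(C(=O)C#Cc2ccc(OCc3ccccc3)c(CC[C@H](C)COCc3ccccc3)c2)c1OC | intermediate (not isolated)
22 | 7-(benzyloxy)-2-{4-(benzyloxy)-3-[(3S)-4-(benzyloxy)-3-methylbutyl]phenyl}-5,6-dimethoxy-4H-chromen-4-one | COc1c(OCc4ccccc4)cc2oc(-c3ccc(OCc5ccccc5)c(CC[C@H](C)COCc6ccccc6)c3)cc(=O)c2c1OC | intermediate
23 | 3-lithio derivative of 22 (lithium at C3 of the chromenone) | COc1c(OCc4ccccc4)cc2oc(-c3ccc(OCc5ccccc5)c(CC[C@H](C)COCc6ccccc6)c3)c([Li])c(=O)c2c1OC | intermediate (not isolated)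
24 | lithium {7-(benzyloxy)-2-{4-(benzyloxy)-3-[(3S)-4-(benzyloxy)-3-methylbutyl]phenyl}-5,6-dimethoxy-4-oxo-4H-chromen-3-yl}trimethoxyborate | [Li+].COc1c(OCc4ccccc4)cc2oc(-c3ccc(OCc5ccccc5)c(CC[C@H](C)COCc6ccccc6)c3)c([B-](OC)(OC)OC)c(=O)c2c1OC | intermediate (not isolated)
25 | 7-(benzyloxy)-2-{4-(benzyloxy)-3-[(3S)-4-(benzyloxy)-3-methylbutyl]phenyl}-3-hydroxy-5,6-dimethoxy-4H-chromen-4-one | COc1c(OCc4ccccc4)cc2oc(-c3ccc(OCc5ccccc5)c(CC[C@H](C)COCc6ccccc6)c3)c(O)c(=O)c2c1OC | intermediate
26 | 3,7-dihydroxy-2-{4-hydroxy-3-[(3S)-4-hydroxy-3-methylbutyl]phenyl}-5,6-dimethoxy-4H-chromen-4-one | COc1c(O)cc2oc(-c3ccc(O)c(CC[C@H](C)CO)c3)c(O)c(=O)c2c1OC | target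

**Step count**

Total: 14 steps. Longest linear sequence: 8 steps (1 → 2 → 3 → 5 → 6 → 9 → 22 → 25 → 26; steps 1–5 and 12–14).

**Steps most likely to fail**

1. Step 12 (key step). The caesium arylpropiolate may lose CO2 at 125 °C before it captures the aryne, the sequence may stop at the aryl ester without acyl migration, or the phenoxide may close 5-exo to an aurone. The fallback keeps the aryne insertion but uses a partner that can neither decarboxylate nor cyclise, and builds ring C by the chalcone route. It sets out from 9 and 17 and returns at 22. Silyl triflate 9 with acetic acid, CsF, THF, 125 °C should give 1-[4-(benzyloxy)-6-hydroxy-2,3-dimethoxyphenyl]ethan-1-one F1 with the same regiochemistry. Iodide 17 is converted by iodine–lithium exchange (n-BuLi, THF, −78 °C) and DMF into 4-(benzyloxy)-3-[(3S)-4-(benzyloxy)-3-methylbutyl]benzaldehyde F2. Claisen–Schmidt condensation of F1 and F2 (KOH, EtOH, rt) should give (2E)-1-[4-(benzyloxy)-6-hydroxy-2,3-dimethoxyphenyl]-3-{4-(benzyloxy)-3-[(3S)-4-(benzyloxy)-3-methylbutyl]phenyl}prop-2-en-1-one F3. Oxidative cyclisation of F3 with catalytic I2 in DMSO at 120 °C then gives 22.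

2. Step 13. The amide base may deprotonate a benzylic ether position or add at C2 with opening of the pyranone, or lithiation at C3 may be incomplete. The fallback replaces the anionic sequence by an electrophilic oxidation; it sets out from 22 and returns at 25. Dimethyldioxirane in acetone/CH2Cl2 at 0 °C should epoxidise the C2=C3 bond to give 7-(benzyloxy)-2-{4-(benzyloxy)-3-[(3S)-4-(benzyloxy)-3-methylbutyl]phenyl}-2,3-epoxy-5,6-dimethoxy-2,3-dihydro-4H-chromen-4-one F4 (both cis-epoxide diastereomers, which converge). Catalytic p-toluenesulfonic acid in CH2Cl2 then opens the epoxide and the enol tautomerises to flavonol 25.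

3. Step 4. Bromine may enter at C5 beside the benzyl ether, or the hydroquinone monoether may be oxidised towards the quinone. The fallback installs silicon by directed ortho-metalation instead of bromination and retro-Brook shift; it sets out from 5 and returns at 9. Phenol 5 with isopropyl isocyanate and catalytic Et3N gives 4-(benzyloxy)-2,3-dimethoxyphenyl propan-2-ylcarbamate F5. N-Silylation (Me3SiOTf, TMEDA, Et2O), ortho-lithiation at C6, the only free ortho position (n-BuLi, −78 °C), and Me3SiCl give, after acidic work-up, 4-(benzyloxy)-2,3-dimethoxy-6-(trimethylsilyl)phenyl propan-2-ylcarbamate F6. Carbamate cleavage with Et2NH/DBU in MeCN at 40 °C and triflation of the phenoxide in the same flask with PhNTf2 deliver 9.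

**Further compounds**

F1 | step 12 | 1-[4-(benzyloxy)-6-hydroxy-2,3-dimethoxyphenyl]ethan-1-one | CC(=O)c1c(O)cc(OCc2ccccc2)c(OC)c1OC
F2 | step 12 | 4-(benzyloxy)-3-[(3S)-4-(benzyloxy)-3-methylbutyl]benzaldehyde | O=Cc1ccc(OCc2ccccc2)c(CC[C@H](C)COCc2ccccc2)c1
F3 | step 12 | (2E)-1-[4-(benzyloxy)-6-hydroxy-2,3-dimethoxyphenyl]-3-{4-(benzyloxy)-3-[(3S)-4-(benzyloxy)-3-methylbutyl]phenyl}prop-2-en-1-one | COc1c(OCc2ccccc2)cc(O)c(C(=O)/C=C/c2ccc(OCc3ccccc3)c(CC[C@H](C)COCc3ccccc3)c2)c1OC
F4 | step 13 | 7-(benzyloxy)-2-{4-(benzyloxy)-3-[(3S)-4-(benzyloxy)-3-methylbutyl]phenyl}-2,3-epoxy-5,6-dimethoxy-2,3-dihydro-4H-chromen-4-one (epoxide diastereomers) | COc1c(OCc2ccccc2)cc2OC3(c4ccc(OCc5ccccc5)c(CC[C@H](C)COCc5ccccc5)c4)OC3C(=O)c2c1OC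
F5 | step 4 | 4-(benzyloxy)-2,3-dimethoxyphenyl propan-2-ylcarbamate | COc1c(OC(=O)NC(C)C)ccc(OCc2ccccc2)c1OC
F6 | step 4 | 4-(benzyloxy)-2,3-dimethoxy-6-(trimethylsilyl)phenyl propan-2-ylcarbamate | COc1c(OC(=O)NC(C)C)c([Si](C)(C)C)cc(OCc2ccccc2)c1OC
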